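**Strategy**

The 1,2-dioxane is cut at the O1–C6 bond. C6 is a peroxyketal carbon (bonded to OMe, O1, C5 and side-chain carbon C7) that acid can open and re-close, whereas the C3–O2 stereocentre is inert; the route therefore builds only C3, by reagent-controlled allylation and SN2 inversion with hydroperoxide, and lets acidic methanol close the ring of an acyclic (4S)-γ-hydroperoxy dimethyl ketal that carries an allyl group (latent acetate arm) and a terminal alkyne (coupling handle). One operation forms the O1–C6 bond, the six-membered ring and the C6 stereocentre, funnelled to the epimer with axial methoxy and both chains equatorial. Ozonolysis, oxidation and a last Sonogashira coupling complete the target.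

Key step: step 7

Remark: (−)-Ipc2B(allyl), the reagent derived from (+)-α-pinene, is taken to add its allyl group to the Si face of the unbranched aldehyde 9, which corresponds to the (4R)-alcohol 11; ring atoms are numbered O1, O2, C3 (CH), C4, C5, C6 (peroxyketal carbon).

**Route**

Step 1
Reactants: 1 (5-chloropent-1-yn-1-yl)trimethylsilane; 2 methyl 4-chloro-4-oxobutanoate
Product: 5 methyl 4-oxo-9-(trimethylsilyl)non-8-ynoate, via Grignard reagent 3 (not isolated), via organozinc chloride 4 (not isolated)
Conditions: Mg (BrCH2CH2Br-activated), THF, reflux; ZnCl2, THF, 0 °C; then 2, Pd(PPh3)4 (3 mol %), 0 °C → rt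
Reagents that add atoms: none
Why: Negishi acylation: the alkylzinc chloride, reached by Grignard formation and transmetalation, should couple with the acid chloride under Pd(0) without attacking the methyl ester or the ketone formed, while the C-silyl group masks the acidic alkyne C–H during metalation.

Step 2
Reactants: 5 methyl 4-oxo-9-(trimethylsilyl)non-8-ynoate
Product: 7 methyl 4,4-dimethoxynon-8-ynoate, via silyl ketal 6 (not isolated)
Conditions: HC(OMe)3, p-TsOH·H2O (5 mol %), MeOH, rt; then K2CO3 (excess), rt
Reagents that add atoms: trimethyl orthoformate COC(OC)OC; methanol CO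
Why: Acid-catalysed ketalisation driven by the orthoformate (a methyl ester cannot scramble in methanol), followed in the same flask by carbonate-mediated methanolysis of the C(sp)–Si bond, which also neutralises the acid before concentration.

Step 3
Reactants: 7 methyl 4,4-dimethoxynon-8-ynoate
Product: 9 4,4-dimethoxynon-8-ynal, via aluminium hemiacetal 8 (not isolated)
Conditions: DIBAL-H (1.1 equiv), CH2Cl2, −78 °C; MeOH, then aq. Rochelle salt
Reagents that add atoms: none
Why: Partial ester reduction with DIBAL-H: the tetrahedral aluminium hemiacetal should persist at −78 °C and release the aldehyde only on quench, and the ketal and the terminal alkyne are inert at this temperature.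

Step 4
Reactants: 9 4,4-dimethoxynon-8-ynal
Product: 11 (4R)-7,7-dimethoxydodec-1-en-11-yn-4-ol, via borinate ester 10 (not isolated)
Conditions: (−)-Ipc2BOMe, allylMgBr, Et2O, 0 °C → rt; 9, −78 °C; 3 M NaOH, 30% H2O2, 0 °C → rt; Et3N-deactivated silica
Reagents that add atoms: allylmagnesium bromide C=CC[Mg]Br
Why: Brown asymmetric allylboration: (−)-Ipc2B(allyl), formed in the flask, should deliver allyl through a closed chair transition state to the Si face of the aldehyde and so set C4 as (R) under reagent control, and the basic work-up and amine-buffered silica keep the γ-hydroxy ketal from closing to a cyclic mixed ketal.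

Step 5
Reactants: 11 (4R)-7,7-dimethoxydodec-1-en-11-yn-4-ol
Product: 12 (4R)-7,7-dimethoxydodec-1-en-11-yn-4-yl methanesulfonate
Conditions: MsCl, Et3N, CH2Cl2, −20 → 0 °C; used without delay
Reagents that add atoms: methanesulfonyl chloride CS(=O)(=O)Cl
Why: O-Sulfonylation (mesylation) of the secondary alcohol leaves the C4–O bond untouched, so the configuration is retained, and the basic medium protects the ketal.

Step 6
Reactants: 12 (4R)-7,7-dimethoxydodec-1-en-11-yn-4-yl methanesulfonate
Product: 13 (4S)-4-hydroperoxy-7,7-dimethoxydodec-1-en-11-yne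
Conditions: 50% aq. H2O2 (20 equiv), KOH (2 equiv), MeOH, 0 °C → rt; extractive work-up, no silica
Reagents that add atoms: hydrogen peroxide OO
Why: SN2 displacement of a secondary sulfonate by hydroperoxide anion (the alkaline hydrogen peroxide synthesis of alkyl hydroperoxides) should invert C4 from (R) to (S), since HOO− is a strong α-nucleophile but a weak base, no carbonyl sits β to the leaving group to open an E1cB path, and ketal, alkene and alkyne are stable to base.

Step 7
Reactants: 13 (4S)-4-hydroperoxy-7,7-dimethoxydodec-1-en-11-yne
Product: 14 (3S,6R)-6-methoxy-6-(pent-4-yn-1-yl)-3-(prop-2-en-1-yl)-1,2-dioxane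
Conditions: CSA (10 mol %), dry MeOH (0.05 M), rt, until the C6 epimer ratio is constant; Et3N quench
Reagents that add atoms: methanol CO (the C6 methoxy group exchanges with the solvent during equilibration)
Why: Acid ionises the dimethyl ketal of 13 to a methoxy-stabilised carbenium ion at C6, the terminal oxygen of the hydroperoxide captures it to form the O1–C6 bond, and renewed ionisation of the ring peroxyketal (loss of methanol to the cyclic peroxycarbenium ion, or ring opening) with recapture keeps C6 in equilibrium. The closest known reaction type is the acid-catalysed cyclisation of γ-hydroperoxy ketones and ketals to 3-alkoxy-1,2-dioxanes with peroxyketal exchange. The 1,2-dioxane closes in a 6-exo-trig mode, the hydroperoxide adding to the exocyclic C=O+ bond of the oxocarbenium ion. The new C6 stereocentre is set thermodynamically by the fixed (3S) centre: in the chair with the C3 allyl group equatorial, the (6R) epimer has the methoxy group axial (anomeric stabilisation by an O1 lone pair) and the pentynyl chain equatorial, whereas the (6S) epimer must give up one of these. Only C6 selectivity is needed, because C3 carries no ionisable group and the alkene and alkyne are inert to dilute acid; any minor epimer separated by chromatography can be resubjected to the same conditions.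

Step 8
Reactants: 14 (3S,6R)-6-methoxy-6-(pent-4-yn-1-yl)-3-(prop-2-en-1-yl)-1,2-dioxane
Product: 16 2-[(3S,6R)-6-methoxy-6-(pent-4-yn-1-yl)-1,2-dioxan-3-yl]acetaldehyde, via ozonide 15 (not isolated)
Conditions: O3 (Sudan III end point), CH2Cl2, −78 °C; PPh3 (1.05 equiv), −78 °C → rt; used crude
Reagents that add atoms: ozone [O-][O+]=O
Why: Ozonolysis with reductive work-up (Criegee mechanism): the monosubstituted alkene reacts with ozone far faster than the terminal alkyne, the indicator dye stops the addition at the alkene, and triphenylphosphine should reduce the ozonide much faster than the dialkyl peroxide.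

Step 9
Reactants: 16 2-[(3S,6R)-6-methoxy-6-(pent-4-yn-1-yl)-1,2-dioxan-3-yl]acetaldehyde
Product: 17 2-[(3S,6R)-6-methoxy-6-(pent-4-yn-1-yl)-1,2-dioxan-3-yl]acetic acid
Conditions: NaClO2, NaH2PO4, 2-methylbut-2-ene, t-BuOH/H2O, 0 °C → rt
Reagents that add atoms: sodium chlorite [Na+].[O-]Cl=O
Why: Pinnick oxidation at buffered, weakly acidic pH takes the aldehyde to the acid without base, so the β-peroxy carbonyl unit cannot open by E1cB, and the alkene scavenger removes hypochlorite before it can attack the alkyne.

Step 10
Reactants: 17 2-[(3S,6R)-6-methoxy-6-(pent-4-yn-1-yl)-1,2-dioxan-3-yl]acetic acid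
Product: 18 methyl 2-[(3S,6R)-6-methoxy-6-(pent-4-yn-1-yl)-1,2-dioxan-3-yl]acetate
Conditions: TMSCHN2 (hexanes), PhMe/MeOH (4:1), 0 °C → rt
Reagents that add atoms: (trimethylsilyl)diazomethane C[Si](C)(C)C=[N+]=[N-]
Why: Esterification with (trimethylsilyl)diazomethane in methanol is a neutral O-methylation that avoids both acid (peroxyketal) and base (β-peroxy ester).

Step 11
Reactants: 19 dec-9-en-1-ol
Product: 20 dec-9-enal
Conditions: TEMPO (10 mol %), PhI(OAc)2 (1.1 equiv), CH2Cl2, rt
Reagents that add atoms: none
Why: TEMPO/PhI(OAc)2 oxidation (oxoammonium-mediated) should stop at the aldehyde and leave the terminal alkene alone.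

Step 12
Reactants: 20 dec-9-enal
Product: 21 (1E)-1-iodoundeca-1,10-diene
Conditions: CrCl2 (6 equiv), CHI3 (2 equiv), 1,4-dioxane/THF (6:1), 0 °C → rt
Reagents that add atoms: iodoform IC(I)I
Why: Takai olefination: the gem-dichromium species from iodoform adds to the aldehyde and eliminates to give the (E)-vinyl iodide preferentially, the dioxane cosolvent being chosen to raise the E preference.

Step 13
Reactants: 18 methyl 2-[(3S,6R)-6-methoxy-6-(pent-4-yn-1-yl)-1,2-dioxan-3-yl]acetate; 21 (1E)-1-iodoundeca-1,10-diene
Product: 22 methyl 2-[(3S,6R)-6-[(6E)-hexadeca-6,15-dien-4-yn-1-yl]-6-methoxy-1,2-dioxan-3-yl]acetate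
Conditions: Pd(PPh3)4 (5 mol %), CuI (10 mol %), Et3N, THF (degassed), rt
Reagents that add atoms: none
Why: Sonogashira coupling of the terminal alkyne with the vinyl iodide should proceed at room temperature with retention of the E geometry, a saturated dialkyl peroxide should tolerate the Pd/Cu system, and the tertiary amine is too weak a base to open the β-peroxy ester.

**Compound list**

1 | (5-chloropent-1-yn-1-yl)trimethylsilane | C[Si](C)(C)C#CCCCCl | starting material
2 | methyl 4-chloro-4-oxobutanoate | COC(=O)CCC(=O)Cl | starting material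
3 | [5-(trimethylsilyl)pent-4-yn-1-yl]magnesium chloride | C[Si](C)(C)C#CCCC[Mg]Cl | intermediate
4 | [5-(trimethylsilyl)pent-4-yn-1-yl]zinc chloride | C[Si](C)(C)C#CCCC[Zn]Cl | intermediate
5 | methyl 4-oxo-9-(trimethylsilyl)non-8-ynoate | COC(=O)CCC(=O)CCCC#C[Si](C)(C)C | intermediate
6 | methyl 4,4-dimethoxy-9-(trimethylsilyl)non-8-ynoate | COC(=O)CCC(OC)(OC)CCCC#C[Si](C)(C)C | intermediate
7 | methyl 4,4-dimethoxynon-8-ynoate | COC(=O)CCC(OC)(OC)CCCC#C | intermediate
8 | diisobutylaluminium hemiacetal of 7, [(1,4,4-trimethoxynon-8-yn-1-yl)oxy]bis(2-methylpropyl)alumane | COC(CCC(OC)(OC)CCCC#C)O[Al](CC(C)C)CC(C)C | intermediate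
9 | 4,4-dimethoxynon-8-ynal | O=CCCC(OC)(OC)CCCC#C | intermediate
10 | (4R)-7,7-dimethoxydodec-1-en-11-yn-4-yl diisopinocampheylborinate | C=CC[C@H](OB([C@@H]1C[C@@H]2C[C@H]([C@H]1C)C2(C)C)[C@@H]1C[C@@H]2C[C@H]([C@H]1C)C2(C)C)CCC(OC)(OC)CCCC#C | intermediate
11 | (4R)-7,7-dimethoxydodec-1-en-11-yn-4-ol | C=CC[C@H](O)CCC(OC)(OC)CCCC#C | intermediate
12 | (4R)-7,7-dimethoxydodec-1-en-11-yn-4-yl methanesulfonate | C=CC[C@H](OS(C)(=O)=O)CCC(OC)(OC)CCCC#C | intermediate
13 | (4S)-4-hydroperoxy-7,7-dimethoxydodec-1-en-11-yne | C#CCCCC(OC)(OC)CC[C@@H](CC=C)OO | intermediate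
14 | (3S,6R)-6-methoxy-6-(pent-4-yn-1-yl)-3-(prop-2-en-1-yl)-1,2-dioxane | C#CCCC[C@]1(OC)CC[C@@H](CC=C)OO1 | intermediate
15 | 3-{[(3S,6R)-6-methoxy-6-(pent-4-yn-1-yl)-1,2-dioxan-3-yl]methyl}-1,2,4-trioxolane (both configurations at the trioxolane carbon) | C#CCCC[C@]1(OC)CC[C@@H](CC2OCOO2)OO1 | intermediate
16 | 2-[(3S,6R)-6-methoxy-6-(pent-4-yn-1-yl)-1,2-dioxan-3-yl]acetaldehyde | C#CCCC[C@]1(OC)CC[C@@H](CC=O)OO1 | intermediate
17 | 2-[(3S,6R)-6-methoxy-6-(pent-4-yn-1-yl)-1,2-dioxan-3-yl]acetic acid | C#CCCC[C@]1(OC)CC[C@@H](CC(=O)O)OO1 | intermediate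
18 | methyl 2-[(3S,6R)-6-methoxy-6-(pent-4-yn-1-yl)-1,2-dioxan-3-yl]acetate | C#CCCC[C@]1(OC)CC[C@@H](CC(=O)OC)OO1 | intermediate
19 | dec-9-en-1-ol | C=CCCCCCCCCO | starting material
20 | dec-9-enal | C=CCCCCCCCC=O | intermediate
21 | (1E)-1-iodoundeca-1,10-diene | C=CCCCCCCC/C=C/I | intermediate
22 | methyl 2-[(3S,6R)-6-[(6E)-hexadeca-6,15-dien-4-yn-1-yl]-6-methoxy-1,2-dioxan-3-yl]acetate | C=CCCCCCCC/C=C/C#CCCC[C@]1(OC)CC[C@@H](CC(=O)OC)OO1 | target

**Step count**

Total: 13 steps. Longest linear sequence: 11 steps (steps 1–10 and 13).

**Steps most likely to fail**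

Step 6. Substitution at the secondary carbon is slow in aqueous methanol, so loss of the sulfonate by E2 toward the allylic CH2, or ionisation assisted by a ketal oxygen, may overtake it. The fallback sets out from mesylate 12 and uses a protected hydrogen peroxide in a dipolar aprotic medium. 2-Methoxyprop-2-yl hydroperoxide (made by ozonolysis of 2,3-dimethylbut-2-ene in methanol) would be alkylated with CsOH·H2O in DMF at 0 °C, an SN2 reaction that should give, with inversion, the mixed peroxyketal 2-{[(4S)-7,7-dimethoxydodec-1-en-11-yn-4-yl]peroxy}-2-methoxypropane F1. CSA in methanol would then pass the acetone ketal to the solvent, free hydroperoxide 13 in the flask and close it under the same acid, so the fallback comes back to the route at 14.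

Step 7. Ring closure and C6 equilibration may stay incomplete, because bulk methanol holds part of the material as the open dimethyl ketal and damps the anomeric preference, and long exposure to acid may degrade the peroxide. The fallback sets out from 13 and closes the ring on the ketone instead of the ketal. Mild hydrolysis (AcOH/THF/H2O, rt) would free the γ-hydroperoxy ketone, which should close by carbonyl addition to the cyclic peroxyhemiketal (6S)-3-(pent-4-yn-1-yl)-6-(prop-2-en-1-yl)-1,2-dioxan-3-ol F2. Hydroxyl would then be exchanged for methoxyl with a few equivalents of methanol, trimethyl orthoformate as water scavenger and PPTS in CH2Cl2. In this medium bulk methanol is absent and the low polarity should strengthen the axial-methoxy bias. The fallback comes back at 14.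

Step 12. Incomplete E selectivity in the chromium olefination would carry a Z-configured iodide into the last step, where the enyne isomers are unlikely to separate. The fallback sets out from aldehyde 20. Seyferth–Gilbert homologation with the Ohira–Bestmann reagent (K2CO3, MeOH) would give undec-1-en-10-yne F3. Hydrozirconation with Cp2Zr(H)Cl (1 equiv, THF; the terminal alkyne should react ahead of the terminal alkene) and iodinolysis with I2 would then fix the E geometry by syn addition and retention. The fallback comes back at 21.

**Further compounds**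

F1 | step 6 | 2-{[(4S)-7,7-dimethoxydodec-1-en-11-yn-4-yl]peroxy}-2-methoxypropane | C#CCCCC(OC)(OC)CC[C@@H](CC=C)OOC(C)(C)OC
F2 | step 7 | (6S)-3-(pent-4-yn-1-yl)-6-(prop-2-en-1-yl)-1,2-dioxan-3-ol (hemiketal carbon equilibrating) | C#CCCCC1(O)CC[C@@H](CC=C)OO1
F3 | step 12 | undec-1-en-10-yne | C=CCCCCCCCC#C
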